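With pre-initiator and transfer agent charged alike, Tuesday's and Thursday's runs could not lie so close on one percentage curve unless free monomer entered its own loss near the first power, and their free monomer charges differ by a factor of 1.57.

the same everywhere: pre-initiator 0.50 mM
- Thursday's: free monomer 0.028 M; transfer agent 0.60 mM; run made earlier
- Tuesday's: free monomer 0.044 M; transfer agent 0.60 mM; run made earlier
- flask: free monomer 0.020 M; transfer agent 0.600 mM; time 3.0 min

| run | time / min | monomer in chains / % | free monomer / % |
|---|---|---|---|
| Thursday's | 0.250 | 1 | 101 |
| Thursday's | 0.667 | 1 | 100 |
| Thursday's | 1.50 | 8 | 92 |
| Thursday's | 4.00 | 32 | 70 |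
| Tuesday's | 0.833 | 4 | 96 |
| Tuesday's | 2.00 | 15 | 85 |
| Tuesday's | 2.50 | 17 | 80 |
| Tuesday's | 4.00 | 33 | 67 |

(scatter of a reading: 1.5 percentage points)

- the average divides the monomer in chains by the number of chains begun, living and dead together
- reactions considered so far: free monomer + initiator -> living end + monomer in chains; free monomer + living end -> monomer in chains + living end; living end + transfer agent -> dead chain; pre-initiator -> initiator
- the earlier runs do not show the number of chains; that part of a forecast is a guess

- average number of monomer units in a chain (chains begun, living or dead) at 3.0 min
- part of the free monomer that has reacted at 3.0 min

Read down the columns of free monomer. Thursday's run still shows 100 % at 0.667 min and Tuesday's 96 % at 0.833 min, so the start is slow. At 4.00 min the runs stand at 70 % and 67 %, with a scatter of 1.5 percentage points on each reading. Pre-initiator releases initiator, initiator starts living ends, and living ends add free monomer until transfer agent ends them. On this scheme free monomer falls in a nearly pseudo-first-order way, with a rate constant that changes along with the concentration of the living end.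

Call the natural logarithm of charged over present free monomer the exposure. Tuesday's reading at 2.50 min gives 0.223, and the mean of the last readings gives 0.379. My straight line between them reaches 0.275 at 3.0 min, my estimate of the exposure of the flask. That estimate means 24.0 % reacted. Chains begun cannot exceed the 0.50 mM of pre-initiator charged, so with my estimated conversion the average comes to at least 9.62 units.

The forecast differs from my conversion, with 22 % reacted, and gives 20 units. Of the chains it writes: “The number of chains is a guess.”

The flask gives 21.5 % reacted and an average of 13.7 units.

    free monomer + initiator → living end + monomer in chains (k = 1.98 M⁻¹ s⁻¹)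
    free monomer + living end → monomer in chains + living end, rate k2*[living end]*[free monomer] (k = 11.3 M⁻¹ s⁻¹)
    living end + transfer agent → dead chain (kL = 13.4 M⁻¹ s⁻¹)
    pre-initiator → initiator (k = 0.00679 s⁻¹)

The flask keeps 78.5 % of its free monomer, an exposure of 0.243 against the interpolated 0.275. The neighbouring flask is charged with 0.012 M of free monomer, other charges and time held. Carried over unchanged, 0.275 predicts 24.0 % reacted there and the flask's 0.243 predicts 21.6 %, while the neighbour reaches 19.7 %. Scaling the flask's average by the charge ratio of 0.600 predicts 8.20 units, and the neighbour's average stands at 8.26.

All runs come from a simulation with made-up constants; noise was put on by code.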